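## Retrosynthetic overview

1. Lespeflorin B1 (15) comes from its 7,4'-bis-MOM ether 14 by acid in the last step. The A and B rings are bought as bromoarenes, and the pyranone C-ring is the only ring formed.
2. The strategy rests on the α-ketol of the C-ring (C4 ketone next to the C3 carbinol) and on C2, a benzylic, O1-bearing centre that epimerises when it sits α to an aldehyde. The C3–C4 bond is cut to dialdehyde 13. Forward, a chiral carbene closes it (A-ring CHO as acyl anion, aliphatic CHO as acceptor) with dynamic kinetic resolution at C2.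
3. 13 comes from ester–aldehyde 11 by reducing both carbonyls and oxidising both alcohols. The O1–C2 bond of 11 comes from salicylaldehyde 5 and α-bromo arylacetate 10 (Williamson).
4. 5 and 10 come from bromophenols 1 and 6 by MOM protection and Stille prenylation with stannane 4.

Key step: step 9

Assumptions: (a) 1, 4 and 6 are taken as catalogue compounds. (b) The sense of induction of the aminoindanol triazolium in this closure is not predicted with certainty; both antipodes exist, and the one that leads to the (2R,3R) series (fixed by a pilot run) is the one used.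

## Route

Step 1
Reactants: 1 5-bromo-2,4-dihydroxybenzaldehyde; 2 chloromethyl methyl ether
Product: 3 5-bromo-2-hydroxy-4-(methoxymethoxy)benzaldehyde
Conditions: MOMCl (1.1 equiv), K2CO3, acetone, 0 °C → rt
Reagents that add atoms: chloromethyl methyl ether (2), COCCl
Why: Williamson-type O-alkylation; the 4-OH (para to CHO, not hydrogen-bonded) is the more acidic and more nucleophilic phenol, while the 2-OH stays locked in its hydrogen bond to the aldehyde, so one equivalent of MOMCl should give the 4-mono-ether.

Step 2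
Reactants: 3 5-bromo-2-hydroxy-4-(methoxymethoxy)benzaldehyde; 4 tributyl(3-methylbut-2-en-1-yl)stannane
Product: 5 2-hydroxy-4-(methoxymethoxy)-5-(3-methylbut-2-en-1-yl)benzaldehyde
Conditions: 4 (1.3 equiv), Pd(PPh3)4 (5 mol %), DMF, 95 °C, degassed
Reagents that add atoms: tributyl(3-methylbut-2-en-1-yl)stannane (4), CCCC[Sn](CCCC)(CCCC)CC=C(C)C
Why: Migita–Kosugi–Stille coupling; oxidative addition to the aryl bromide, transmetalation of the allylic stannane and reductive elimination at the less substituted allyl terminus should give the linear prenyl arene, and the neutral conditions tolerate the phenol, the aldehyde and the MOM ether.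

Step 3
Reactants: 6 methyl 2-(3-bromo-4-hydroxyphenyl)acetate; 2 chloromethyl methyl ether
Product: 7 methyl 2-[3-bromo-4-(methoxymethoxy)phenyl]acetate
Conditions: MOMCl (1.2 equiv), K2CO3, acetone, rt
Reagents that add atoms: chloromethyl methyl ether (2), COCCl
Why: Williamson-type O-alkylation of the only acidic OH; carbonate is too weak to enolise the arylacetate.

Step 4
Reactants: 7 methyl 2-[3-bromo-4-(methoxymethoxy)phenyl]acetate; 4 tributyl(3-methylbut-2-en-1-yl)stannane
Product: 8 methyl 2-[4-(methoxymethoxy)-3-(3-methylbut-2-en-1-yl)phenyl]acetate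
Conditions: 4 (1.3 equiv), Pd(PPh3)4 (5 mol %), DMF, 95 °C, degassed
Reagents that add atoms: tributyl(3-methylbut-2-en-1-yl)stannane (4), CCCC[Sn](CCCC)(CCCC)CC=C(C)C
Why: Migita–Kosugi–Stille coupling as in step 2; the ester and the MOM ether are inert, and the linear prenyl isomer is expected from reductive elimination at the unhindered allyl terminus.

Step 5
Reactants: 8 methyl 2-[4-(methoxymethoxy)-3-(3-methylbut-2-en-1-yl)phenyl]acetate
Product: 10 methyl 2-bromo-2-[4-(methoxymethoxy)-3-(3-methylbut-2-en-1-yl)phenyl]acetate (racemic), via silyl ketene acetal 9 (not isolated)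
Conditions: LiHMDS (1.1 equiv), TMSCl (1.2 equiv), THF, −78 °C; then NBS (1.05 equiv), −78 °C; short silica plug, used at once
Reagents that add atoms: N-bromosuccinimide, O=C1CCC(=O)N1Br; chlorotrimethylsilane, C[Si](C)(C)Cl (silicon only in 9)
Why: α-Halogenation of an ester through its silyl ketene acetal; the electron-rich ketene acetal 9 should be brominated by NBS at −78 °C far faster than the trisubstituted prenyl alkene, and no free enolate is present to cause double bromination; the new centre is racemic, which is what the route needs.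

Step 6
Reactants: 5 2-hydroxy-4-(methoxymethoxy)-5-(3-methylbut-2-en-1-yl)benzaldehyde; 10 methyl 2-bromo-2-[4-(methoxymethoxy)-3-(3-methylbut-2-en-1-yl)phenyl]acetate
Product: 11 methyl 2-[2-formyl-5-(methoxymethoxy)-4-(3-methylbut-2-en-1-yl)phenoxy]-2-[4-(methoxymethoxy)-3-(3-methylbut-2-en-1-yl)phenyl]acetate (racemic)
Conditions: K2CO3 (1.5 equiv), DMF, 0 °C → rt
Reagents that add atoms: none
Why: Williamson ether synthesis (SN2 at a benzylic α-halo ester) by the salicylaldehyde phenoxide, the classical entry to 2-(2-formylphenoxy)-2-arylacetates; carbonate at room temperature should keep enolate aldol onto the neighbouring aldehyde slow, and the racemic centre (future C2) needs no control.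

Step 7
Reactants: 11 the ester–aldehyde from step 6
Product: 12 2-[2-(hydroxymethyl)-5-(methoxymethoxy)-4-(3-methylbut-2-en-1-yl)phenoxy]-2-[4-(methoxymethoxy)-3-(3-methylbut-2-en-1-yl)phenyl]ethan-1-ol (racemic)
Conditions: LiAlH4 (1.5 equiv), THF, 0 °C; aqueous Rochelle-salt work-up
Reagents that add atoms: none
Why: Hydride reduction of both the aldehyde and the ester; aryl ethers, MOM acetals and isolated alkenes are inert, and reducing both carbonyls removes any need to tell them apart.

Step 8
Reactants: 12 the diol from step 7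
Product: 13 2-[2-formyl-5-(methoxymethoxy)-4-(3-methylbut-2-en-1-yl)phenoxy]-2-[4-(methoxymethoxy)-3-(3-methylbut-2-en-1-yl)phenyl]acetaldehyde (racemic, C2 labile)
Conditions: Dess–Martin periodinane (2.5 equiv), NaHCO3 (solid), CH2Cl2, 0 °C → rt; aq. NaHCO3 wash, crude used at once
Reagents that add atoms: none
Why: Dess–Martin oxidation of the benzylic and the primary alcohol to the two aldehydes under buffered, non-basic conditions that should neither enolise nor over-oxidise the α-aryloxy aldehyde.

Step 9
Reactants: 13 the racemic dialdehyde from step 8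
Product: 14 (2R,3R)-3-hydroxy-7-(methoxymethoxy)-2-[4-(methoxymethoxy)-3-(3-methylbut-2-en-1-yl)phenyl]-6-(3-methylbut-2-en-1-yl)chroman-4-one (2,3-trans)
Conditions: aminoindanol-derived N-C6F5 triazolium tetrafluoroborate (15 mol %, antipode as assumed above), i-Pr2NEt (1.0 equiv), toluene, 0 °C → rt, Ar
Reagents that add atoms: none
Why: The triazolylidene freed by the amine adds to the A-ring aldehyde, proton transfer gives the Breslow enaminol, and its C4 attacks the tethered aliphatic aldehyde carbon (C3) before the carbene is expelled; the closest known reaction type is the carbene-catalysed intramolecular crossed benzoin of 2-(2-oxoalkoxy)benzaldehydes to 3-hydroxychroman-4-ones, established with ketone acceptors, together with its dynamic kinetic variants on substrates that carry an acidic stereocentre next to the acceptor carbonyl. The six-membered C-ring (O1–C2–C3–C4–C4a–C8a) closes 6-exo-trig at the C3 carbonyl (enolexo with respect to the enaminol). C3 is set by the catalyst: the indane wall and the N-aryl group leave one face of the enaminol open, and the hydrogen bond from the enaminol OH to the incoming aldehyde oxygen fixes its orientation so that the Si face of the CHO is attacked (3R). C2 is set by dynamic kinetic resolution: the α-aryl-α-aryloxy aldehyde racemises through its enol under the amine, and only the (R)-epimer reaches the chair-like transition state with the B-ring aryl pseudo-equatorial and anti to the forming C3–O bond, which should give the 2,3-trans product. The step needs donor/acceptor chemoselectivity: the aliphatic aldehyde is the better electrophile but its α-carbon carries both an aryl and an aryloxy group, which should slow Breslow formation there (a path that would expel the aryloxide), whereas salicylaldehyde ethers are proven acyl-anion donors with this catalyst class, and the conjugated aryl ketone is also the thermodynamic α-ketol. A weak, hindered base at or below room temperature should keep enolate aldol onto the aryl aldehyde and epimerisation of the product at C3 slow.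

Step 10
Reactants: 14 the bis-MOM dihydroflavonol from step 9
Product: 15 lespeflorin B1, (2R,3R)-3,7-dihydroxy-2-[4-hydroxy-3-(3-methylbut-2-en-1-yl)phenyl]-6-(3-methylbut-2-en-1-yl)chroman-4-one
Conditions: HCl (3 M aq.), MeOH, 40 °C
Reagents that add atoms: none
Why: Acid-catalysed acetal cleavage (transacetalisation with methanol) of the two aryl MOM ethers; dilute acid at mild temperature should leave the ortho-prenyl phenols uncyclised and does not touch C2 or C3, the 2,3-trans isomer being also the thermodynamic one.

## Compound list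

1 | 5-bromo-2,4-dihydroxybenzaldehyde | O=Cc1cc(Br)c(O)cc1O | starting material
2 | chloromethyl methyl ether | COCCl | starting material
3 | 5-bromo-2-hydroxy-4-(methoxymethoxy)benzaldehyde | O=Cc1cc(Br)c(OCOC)cc1O | intermediate
4 | tributyl(3-methylbut-2-en-1-yl)stannane | CCCC[Sn](CCCC)(CCCC)CC=C(C)C | starting material
5 | 2-hydroxy-4-(methoxymethoxy)-5-(3-methylbut-2-en-1-yl)benzaldehyde | O=Cc1cc(CC=C(C)C)c(OCOC)cc1O | intermediate
6 | methyl 2-(3-bromo-4-hydroxyphenyl)acetate | COC(=O)Cc1ccc(O)c(Br)c1 | starting material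
7 | methyl 2-[3-bromo-4-(methoxymethoxy)phenyl]acetate | COC(=O)Cc1ccc(OCOC)c(Br)c1 | intermediate
8 | methyl 2-[4-(methoxymethoxy)-3-(3-methylbut-2-en-1-yl)phenyl]acetate | COC(=O)Cc1ccc(OCOC)c(CC=C(C)C)c1 | intermediate
9 | {1-methoxy-2-[4-(methoxymethoxy)-3-(3-methylbut-2-en-1-yl)phenyl]ethenyl}oxy(trimethyl)silane (silyl ketene acetal, E/Z mixture, not isolated) | COC(O[Si](C)(C)C)=Cc1ccc(OCOC)c(CC=C(C)C)c1 | intermediate
10 | methyl 2-bromo-2-[4-(methoxymethoxy)-3-(3-methylbut-2-en-1-yl)phenyl]acetate (racemic) | COC(=O)C(Br)c1ccc(OCOC)c(CC=C(C)C)c1 | intermediate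
11 | methyl 2-[2-formyl-5-(methoxymethoxy)-4-(3-methylbut-2-en-1-yl)phenoxy]-2-[4-(methoxymethoxy)-3-(3-methylbut-2-en-1-yl)phenyl]acetate (racemic) | COC(=O)C(Oc1cc(OCOC)c(CC=C(C)C)cc1C=O)c1ccc(OCOC)c(CC=C(C)C)c1 | intermediate
12 | 2-[2-(hydroxymethyl)-5-(methoxymethoxy)-4-(3-methylbut-2-en-1-yl)phenoxy]-2-[4-(methoxymethoxy)-3-(3-methylbut-2-en-1-yl)phenyl]ethan-1-ol (racemic) | OCC(Oc1cc(OCOC)c(CC=C(C)C)cc1CO)c1ccc(OCOC)c(CC=C(C)C)c1 | intermediate
13 | 2-[2-formyl-5-(methoxymethoxy)-4-(3-methylbut-2-en-1-yl)phenoxy]-2-[4-(methoxymethoxy)-3-(3-methylbut-2-en-1-yl)phenyl]acetaldehyde (racemic) | O=CC(Oc1cc(OCOC)c(CC=C(C)C)cc1C=O)c1ccc(OCOC)c(CC=C(C)C)c1 | intermediate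
14 | (2R,3R)-3-hydroxy-7-(methoxymethoxy)-2-[4-(methoxymethoxy)-3-(3-methylbut-2-en-1-yl)phenyl]-6-(3-methylbut-2-en-1-yl)chroman-4-one | CC(C)=CCc1cc([C@H]2Oc3cc(OCOC)c(CC=C(C)C)cc3C(=O)[C@@H]2O)ccc1OCOC | intermediate
15 | lespeflorin B1 | CC(C)=CCc1cc([C@H]2Oc3cc(O)c(CC=C(C)C)cc3C(=O)[C@@H]2O)ccc1O | target

## Step count and risks

Total steps: 10. Longest linear sequence: 8 (steps 3–10, from 6).

**Step 9 (carbene ring closure).** Three processes may defeat it:
- The carbene may be taken up by the aliphatic aldehyde, whose Breslow intermediate would expel the A-ring aryloxide and end in redox esterification.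
- Base-induced aldol closure to a dihydrobenzofuranol may outrun the benzoin.
- The catalyst may discriminate the two C2 epimers poorly.

Fallback: an epoxychalcone route that needs no acyl anion, setting out from 5 and coming back at 15. Phenol 5 would be capped at O2 with 2 (NaH, DMF) to give 2,4-bis(methoxymethoxy)-5-(3-methylbut-2-en-1-yl)benzaldehyde F1. MeMgBr should then give 1-[2,4-bis(methoxymethoxy)-5-(3-methylbut-2-en-1-yl)phenyl]ethan-1-ol F2, and MnO2 the ketone 1-[2,4-bis(methoxymethoxy)-5-(3-methylbut-2-en-1-yl)phenyl]ethan-1-one F3. Commercial 3-bromo-4-hydroxybenzaldehyde (O=Cc1ccc(O)c(Br)c1) would be protected with 2 (K2CO3, acetone) to 3-bromo-4-(methoxymethoxy)benzaldehyde F4 and coupled with 4 (Pd(PPh3)4, DMF) to 4-(methoxymethoxy)-3-(3-methylbut-2-en-1-yl)benzaldehyde F5. Claisen–Schmidt condensation of F3 with F5 (KOH, EtOH) should give (E)-1-[2,4-bis(methoxymethoxy)-5-(3-methylbut-2-en-1-yl)phenyl]-3-[4-(methoxymethoxy)-3-(3-methylbut-2-en-1-yl)phenyl]prop-2-en-1-one F6. Juliá–Colonna epoxidation (poly-L-leucine, urea–H2O2, DBU, THF) is nucleophilic and should spare the prenyl alkenes, giving [2,4-bis(methoxymethoxy)-5-(3-methylbut-2-en-1-yl)phenyl]{(2R,3S)-3-[4-(methoxymethoxy)-3-(3-methylbut-2-en-1-yl)phenyl]oxiran-2-yl}methanone F7. HCl in MeOH would then remove all three MOM groups, and the freed 2'-phenol should open the epoxide at the benzylic carbon with inversion, giving 15 directly with both centres fixed by the epoxide.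

**Step 8 (double oxidation).** The dialdehyde may be lost through hydration, enol oxidation or aldol self-condensation during oxidation and handling.

Fallback: partial reduction with the aryl aldehyde masked, setting out from 11 and coming back at 13. The aryl aldehyde of 11 would be converted to its dimethyl acetal (HC(OMe)3, cat. PPTS, MeOH, rt) to give methyl 2-[2-(dimethoxymethyl)-5-(methoxymethoxy)-4-(3-methylbut-2-en-1-yl)phenoxy]-2-[4-(methoxymethoxy)-3-(3-methylbut-2-en-1-yl)phenyl]acetate F8. DIBAL-H at −78 °C should stop at the aldehyde stage of the α-aryloxy ester and give 2-[2-(dimethoxymethyl)-5-(methoxymethoxy)-4-(3-methylbut-2-en-1-yl)phenoxy]-2-[4-(methoxymethoxy)-3-(3-methylbut-2-en-1-yl)phenyl]acetaldehyde F9. Brief treatment with PPTS in aqueous acetone should hydrolyse the electron-rich aryl acetal faster than the MOM ethers and release 13 just before step 9.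

**Step 6 (etherification).** The doubly activated benzylic bromide may ionise and be lost to hydrolysis before the hydrogen-bonded phenoxide captures it, and the acidic α-C–H of the product may add to the neighbouring aldehyde under the basic conditions.

Fallback: a neutral Mitsunobu coupling, setting out from 8 (with 5) and coming back at 11. The potassium enolate of 8 (KHMDS, THF, −78 °C) would be hydroxylated with 2-(phenylsulfonyl)-3-phenyloxaziridine to methyl 2-hydroxy-2-[4-(methoxymethoxy)-3-(3-methylbut-2-en-1-yl)phenyl]acetate F10. Mitsunobu etherification of F10 with phenol 5 (PPh3, DIAD, toluene, 0 °C) should then form the O1–C2 bond and give 11.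

Further compounds
F1 | step 9 | 2,4-bis(methoxymethoxy)-5-(3-methylbut-2-en-1-yl)benzaldehyde | O=Cc1cc(CC=C(C)C)c(OCOC)cc1OCOC
F2 | step 9 | 1-[2,4-bis(methoxymethoxy)-5-(3-methylbut-2-en-1-yl)phenyl]ethan-1-ol (racemic) | CC(O)c1cc(CC=C(C)C)c(OCOC)cc1OCOC
F3 | step 9 | 1-[2,4-bis(methoxymethoxy)-5-(3-methylbut-2-en-1-yl)phenyl]ethan-1-one | CC(=O)c1cc(CC=C(C)C)c(OCOC)cc1OCOC
F4 | step 9 | 3-bromo-4-(methoxymethoxy)benzaldehyde | O=Cc1ccc(OCOC)c(Br)c1
F5 | step 9 | 4-(methoxymethoxy)-3-(3-methylbut-2-en-1-yl)benzaldehyde | O=Cc1ccc(OCOC)c(CC=C(C)C)c1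
F6 | step 9 | (E)-1-[2,4-bis(methoxymethoxy)-5-(3-methylbut-2-en-1-yl)phenyl]-3-[4-(methoxymethoxy)-3-(3-methylbut-2-en-1-yl)phenyl]prop-2-en-1-one | O=C(/C=C/c1ccc(OCOC)c(CC=C(C)C)c1)c1cc(CC=C(C)C)c(OCOC)cc1OCOC
F7 | step 9 | [2,4-bis(methoxymethoxy)-5-(3-methylbut-2-en-1-yl)phenyl]{(2R,3S)-3-[4-(methoxymethoxy)-3-(3-methylbut-2-en-1-yl)phenyl]oxiran-2-yl}methanone | O=C([C@@H]1O[C@H]1c2ccc(OCOC)c(CC=C(C)C)c2)c3cc(CC=C(C)C)c(OCOC)cc3OCOC
F8 | step 8 | methyl 2-[2-(dimethoxymethyl)-5-(methoxymethoxy)-4-(3-methylbut-2-en-1-yl)phenoxy]-2-[4-(methoxymethoxy)-3-(3-methylbut-2-en-1-yl)phenyl]acetate (racemic) | COC(=O)C(Oc1cc(OCOC)c(CC=C(C)C)cc1C(OC)OC)c1ccc(OCOC)c(CC=C(C)C)c1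
F9 | step 8 | 2-[2-(dimethoxymethyl)-5-(methoxymethoxy)-4-(3-methylbut-2-en-1-yl)phenoxy]-2-[4-(methoxymethoxy)-3-(3-methylbut-2-en-1-yl)phenyl]acetaldehyde (racemic) | O=CC(Oc1cc(OCOC)c(CC=C(C)C)cc1C(OC)OC)c1ccc(OCOC)c(CC=C(C)C)c1
F10 | step 6 | methyl 2-hydroxy-2-[4-(methoxymethoxy)-3-(3-methylbut-2-en-1-yl)phenyl]acetate (racemic) | COC(=O)C(O)c1ccc(OCOC)c(CC=C(C)C)c1
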